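The numbers in the tables were computed for an exercise; the scatter is artificial.

The winter run carries more catalyst than the summer run, about twice as much, on the same charge of starting material.

| flask | starting material | catalyst | remark | time |
|---|---|---|---|---|
| summer | 0.050 M | 0.94 mol% | run made earlier |  |
| winter | 0.050 M | 2.1 mol% | run made earlier |  |
| flask | 0.050 M | 1.4 mol% |  | 30 min |

| run | time / min | product / % | starting material / % |
|---|---|---|---|
| summer | 5.00 | 14 | 60 |
| summer | 10.0 | 27 | 37 |
| summer | 15.0 | 36 | 25 |
| summer | 20.0 | 42 | 15 |
| summer | 25.0 | 42 | 10 |
| summer | 30.0 | 49 | 7 |
| winter | 2.50 | 10 | 78 |
| winter | 4.00 | 17 | 68 |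
| winter | 6.00 | 19 | 58 |
| winter | 10.0 | 28 | 39 |
| winter | 20.0 | 38 | 16 |
| winter | 30.0 | 43 | 7 |

(standard deviation of a reading: 2 percentage points)

- amount of product in percent of the starting material charged, at 1.5 min, 8.0 min and 30 min

- the earlier runs were read with a standard deviation of 2 percentage points

Two numbers don't seem to go together with that. At 10.0 min the summer run reads 27% product and the winter run 28%, and at 30.0 min the winter run reads 43%, less than the 49% of the summer run, with a scatter of 2 points on each reading.

The starting material reads alike in the two runs: at 20.0 min it stands at 15% and 16%, from which I read a first-order constant of 0.0932 min⁻¹. Product and starting material together read 56.0% in the summer run at 30.0 min, so part of the charge stands in some other form. So I reckon the loss of starting material with this one constant for both runs and for the flask, take what the catalyst does as a fast step already settled (a quasi-equilibrium), and reckon with the product share, the product read per starting material lost. The readings at 20.0 min and 30.0 min give 0.511 for the summer run and 0.458 for the winter run, and pooled 0.485. The summer value leans on the single reading of 49%, which stands above the 42% read at 25.0 min, so I read the gap between the two runs as scatter and pool them.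

For the flask this gives me 25.5% at 8.0 min and 45.5% at 30 min. At 1.5 min I expect less than the 6.33% it gives, because the earliest reading of each run gives a share of 0.350 in the summer run and 0.455 in the winter run, both lower than the pooled one.

The forecast, which holds that “More catalyst gives a faster early rise but a lower final yield”, stands at 3.5%, 23.5% and 46.5%.

The flask gives 4.54%, 24.4% and 45.3%.

    starting material → intermediate (k = 0.0730 min⁻¹)
    catalyst + intermediate ⇌ catalyst + product (K = 1.70, k = 1900 L mol⁻¹ min⁻¹)
    starting material ⇌ dormant form (K = 2.50, k = 0.0260 min⁻¹)

At 30.0 min the flask holds 26.9% intermediate and 20.7% dormant form beside its 7.05% starting material, and its product share is 0.487, against the 0.485 read from the earlier runs. Put to use on the winter run at 10.0 min, where 61.0% of the starting material is lost, the pooled share gives 29.6% product, and the reading there is 28%.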